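**Retrosynthetic overview**
- Target ← di-tert-butyl ester (acidolysis last) ← C12–C13 coupling of a C9 2-iodoethyl decalin with 3-bromofuran-2(5H)-one; the C9 chain comes from an allyl group put on the enol triflate of a C9-keto-C8-ester, and dissolving-metal reduction then sets C9 and C8.
- C4 (CH3 α, carboxyl β) ← α-face methylation of the C4 ester enolate; C5 (5α-H) ← hydrogenation of the dienone from the face away from the C10 methyl.
- Key disconnection C1–C10: ring B (C5–C10) with the C8 carboxyl, the C9 oxygen and the C10 methyl is a dearomatised 3-methylsalicylate. Ring A is closed by C-alkylation of the salicylate phenoxide at its methyl-bearing ortho carbon C10 with the C1 iodide tethered through C4.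
- The para carbon C6 could close the same ring size, so it carries a removable bromine. This bromine also holds C4–H in the arene plane, so that the C4 stereocentre (from an oxazolidinone-controlled allylation) fixes C10.
- Ring order: ring B is the starting arene, ring A is formed in the key step, and the butenolide ring is brought in intact.

Key step: step 15

Assumption: positions are given in labdane numbering and β is the face of the C10 methyl group; the enolisable C8 of the β-keto esters 28 and 30 is left open in their SMILES.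

**Route**

Step 1
Reactants: 1 3-bromo-2-methylphenol
Product: 3 4-bromo-2-hydroxy-3-methylbenzaldehyde, via hydroxymethylphenol 2 (not isolated)
Conditions: MgCl2, Et3N, (CH2O)n, MeCN, reflux
Reagents that add atoms: paraformaldehyde (as formaldehyde), C=O
Why: Magnesium phenoxide-directed ortho-formylation reaches only the free ortho carbon (the later C8), the hydroxymethyl adduct 2 being oxidised in the flask by hydride transfer to a second formaldehyde.

Step 2
Reactants: 3 4-bromo-2-hydroxy-3-methylbenzaldehyde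
Product: 4 2-(benzyloxy)-4-bromo-3-methylbenzaldehyde
Conditions: BnBr, K2CO3, DMF, 60 °C
Reagents that add atoms: benzyl bromide, BrCc1ccccc1
Why: Williamson etherification masks the acidic phenol for the palladium and enolate steps.

Step 3
Reactants: 4 2-(benzyloxy)-4-bromo-3-methylbenzaldehyde
Product: 5 2-(benzyloxy)-4-bromo-3-methylbenzoic acid
Conditions: NaClO2, NaH2PO4, 2-methylbut-2-ene, t-BuOH/H2O, 20 °C
Reagents that add atoms: sodium chlorite, [Na+].[O-]Cl=O
Why: Pinnick oxidation converts the aldehyde into the acid without touching the aryl bromide or the benzyl ether, the alkene scavenging HOCl.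

Step 4
Reactants: 5 2-(benzyloxy)-4-bromo-3-methylbenzoic acid
Product: 6 tert-butyl 2-(benzyloxy)-4-bromo-3-methylbenzoate
Conditions: Cl3CC(=NH)Ot-Bu, CH2Cl2/cyclohexane, 20 °C
Reagents that add atoms: tert-butyl 2,2,2-trichloroacetimidate, CC(C)(C)OC(=N)C(Cl)(Cl)Cl
Why: O-alkylation of the acid by the imidate (tert-butyl cation transfer) is insensitive to the ortho substituents and gives an ester that survives every basic step and falls off with acid at the end.

Step 5
Reactants: 6 tert-butyl 2-(benzyloxy)-4-bromo-3-methylbenzoate; 7 dimethyl malonate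
Product: 8 dimethyl 2-[3-(benzyloxy)-4-(tert-butoxycarbonyl)-2-methylphenyl]propanedioate
Conditions: Pd(OAc)2 (2 mol%), P(t-Bu)3·HBF4 (4 mol%), K3PO4, toluene, 80 °C
Reagents that add atoms: none
Why: Palladium-catalysed α-arylation of the malonate enolate forms the C5–C4 bond, the bromide para to the ester being activated for oxidative addition.

Step 6
Reactants: 8 dimethyl 2-[3-(benzyloxy)-4-(tert-butoxycarbonyl)-2-methylphenyl]propanedioate
Product: 10 2-[3-(benzyloxy)-4-(tert-butoxycarbonyl)-2-methylphenyl]acetic acid, via arylmalonic acid 9 (not isolated)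
Conditions: NaOH, MeOH/H2O, 60 °C; then 1 M HCl to pH 2 (0 °C), toluene, 90 °C
Reagents that add atoms: sodium hydroxide (oxygen of the new carboxyl OH), [Na+].[OH-]
Why: Saponification of the two methyl esters and thermal decarboxylation of the arylmalonic acid should give the arylacetic acid, the hindered aryl tert-butyl ester resisting hydroxide.

Step 7
Reactants: 10 2-[3-(benzyloxy)-4-(tert-butoxycarbonyl)-2-methylphenyl]acetic acid; 11 (4S)-4-benzyl-1,3-oxazolidin-2-one
Product: 13 tert-butyl 2-(benzyloxy)-4-{2-[(4S)-4-benzyl-2-oxo-1,3-oxazolidin-3-yl]-2-oxoethyl}-3-methylbenzoate, via mixed pivalic anhydride 12 (not isolated)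
Conditions: t-BuCOCl, Et3N, THF, −20 °C; then 11, LiCl, 20 °C
Reagents that add atoms: none
Why: N-acylation of the oxazolidinone through the mixed anhydride (LiCl/Et3N protocol) attaches the chiral auxiliary under mild conditions.

Step 8
Reactants: 13 tert-butyl 2-(benzyloxy)-4-{2-[(4S)-4-benzyl-2-oxo-1,3-oxazolidin-3-yl]-2-oxoethyl}-3-methylbenzoate; 14 allyl bromide
Product: 16 tert-butyl 2-(benzyloxy)-4-{(2S)-1-[(4S)-4-benzyl-2-oxo-1,3-oxazolidin-3-yl]-1-oxopent-4-en-2-yl}-3-methylbenzoate, via sodium enolate 15 (not isolated)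
Conditions: NaN(SiMe3)2, THF, −78 °C; then 14, −78 → −40 °C
Reagents that add atoms: none
Why: Evans alkylation, in which the chelated (Z)-enolate is allylated on the face opposite the benzyl group of the auxiliary, sets C4 as (S).

Step 9
Reactants: 16 tert-butyl 2-(benzyloxy)-4-{(2S)-1-[(4S)-4-benzyl-2-oxo-1,3-oxazolidin-3-yl]-1-oxopent-4-en-2-yl}-3-methylbenzoate
Product: 18 (2S)-2-[3-(benzyloxy)-4-(tert-butoxycarbonyl)-2-methylphenyl]pent-4-enoic acid, via peroxy acid 17 (not isolated)
Conditions: LiOH, H2O2, THF/H2O, 0 °C; then Na2SO3; HCl to pH 3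
Reagents that add atoms: hydrogen peroxide, OO
Why: Hydroperoxide cleaves the exocyclic imide carbonyl selectively and is too weakly basic to epimerise the benzylic C4 centre.

Step 10
Reactants: 18 (2S)-2-[3-(benzyloxy)-4-(tert-butoxycarbonyl)-2-methylphenyl]pent-4-enoic acid
Product: 19 tert-butyl 2-(benzyloxy)-4-[(2S)-1-tert-butoxy-1-oxopent-4-en-2-yl]-3-methylbenzoate
Conditions: Cl3CC(=NH)Ot-Bu, CH2Cl2/cyclohexane, 20 °C
Reagents that add atoms: tert-butyl 2,2,2-trichloroacetimidate, CC(C)(C)OC(=N)C(Cl)(Cl)Cl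
Why: Base-free imidate esterification keeps the C4 configuration and gives an ester that cannot lactonise onto the later C1 leaving group under basic conditions.

Step 11
Reactants: 19 tert-butyl 2-(benzyloxy)-4-[(2S)-1-tert-butoxy-1-oxopent-4-en-2-yl]-3-methylbenzoate
Product: 21 tert-butyl 2-(benzyloxy)-4-[(2S)-1-tert-butoxy-5-hydroxy-1-oxopentan-2-yl]-3-methylbenzoate, via alkylborane 20 (not isolated)
Conditions: 9-BBN, THF, 0 → 20 °C; then H2O2, aq. NaHCO3, 0 → 20 °C
Reagents that add atoms: hydrogen peroxide, OO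
Why: Anti-Markovnikov hydroboration–oxidation of the terminal alkene gives the primary alcohol (C1), the buffered oxidation sparing the C4 centre.

Step 12
Reactants: 21 tert-butyl 2-(benzyloxy)-4-[(2S)-1-tert-butoxy-5-hydroxy-1-oxopentan-2-yl]-3-methylbenzoate
Product: 22 tert-butyl 4-[(2S)-1-tert-butoxy-5-hydroxy-1-oxopentan-2-yl]-2-hydroxy-3-methylbenzoate
Conditions: H2 (1 atm), 10% Pd/C, EtOAc, 20 °C
Reagents that add atoms: none
Why: Hydrogenolysis of the benzyl ether frees the phenol under neutral conditions, and it is done before any halogen is on the molecule.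

Step 13
Reactants: 22 tert-butyl 4-[(2S)-1-tert-butoxy-5-hydroxy-1-oxopentan-2-yl]-2-hydroxy-3-methylbenzoate
Product: 23 tert-butyl 5-bromo-4-[(2S)-1-tert-butoxy-5-hydroxy-1-oxopentan-2-yl]-2-hydroxy-3-methylbenzoate
Conditions: NBS, MeCN, 0 → 20 °C, dark
Reagents that add atoms: N-bromosuccinimide, O=C1CCC(=O)N1Br
Why: Electrophilic aromatic bromination goes to the only open activated position, para to the hydroxyl (C6), and places there the group that blocks this carbon and directs the conformation at C4 in the key step.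

Step 14
Reactants: 23 tert-butyl 5-bromo-4-[(2S)-1-tert-butoxy-5-hydroxy-1-oxopentan-2-yl]-2-hydroxy-3-methylbenzoate
Product: 24 tert-butyl 5-bromo-4-[(2S)-1-tert-butoxy-5-iodo-1-oxopentan-2-yl]-2-hydroxy-3-methylbenzoate
Conditions: I2, PPh3, imidazole, CH2Cl2, 0 → 20 °C
Reagents that add atoms: iodine, II
Why: Appel-type iodination converts the primary alcohol into the iodide and leaves the hydrogen-bonded salicylate hydroxyl alone.

Step 15
Reactants: 24 tert-butyl 5-bromo-4-[(2S)-1-tert-butoxy-5-iodo-1-oxopentan-2-yl]-2-hydroxy-3-methylbenzoate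
Product: 26 di-tert-butyl 8-bromo-4a-methyl-5-oxo-1,2,3,4,4a,5-hexahydronaphthalene-1,6-dicarboxylate (labdane numbering: 6-bromo-9-oxo-5,7-diene; C4 ester β; C10 methyl β), via potassium phenoxide 25 (not isolated)
Conditions: KOt-Bu (1.0 equiv), t-BuOH, 0.01 M, 25 → 60 °C, Ar
Reagents that add atoms: none
Why: Proposed new method: the potassium phenoxide 25 is an ambident nucleophile whose methyl-bearing ortho carbon C10 displaces iodide from C1 in an intramolecular SN2 reaction, and since C10 carries no hydrogen the product cannot rearomatise and remains a cyclohexa-2,4-dienone; the closest known reaction types are the intramolecular ortho C-alkylation of simple alkylphenoxides by tethered primary halides or sulfonates (Ar2-6 participation) and the C-alkylative dearomatisation of acylphloroglucinol salts, neither shown on a monohydroxy salicylate ester with an unactivated iodide. Ring A closes by a 6-exo-tet attack on C1. Of the other nucleophilic sites, oxygen would have to close an eight-membered ring, C8 carries the ester, and the para carbon C6, which could close the same ring size and would otherwise win through rearomatisation, carries bromine, so that attack there would have to build a quaternary C–Br centre. The new stereocentre C10 is set by C4: allylic 1,3-strain with the C6 bromine holds C4–H in the arene plane, so the tether carbon C3 lies on the α face and the ester on the β face, C1 bonds to the α face of C10 and the methyl group is pushed to the β face, cis to the C4 ester. The step needs C- over O-alkylation, C10 over C6 and α- over β-face attack; these are secured by ring size, by the bromine and by the (S)-configured C4, while t-BuOH (hydrogen-bonded oxygen) and high dilution hold back intermolecular O-alkylation.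

Step 16
Reactants: 26 di-tert-butyl 8-bromo-4a-methyl-5-oxo-1,2,3,4,4a,5-hexahydronaphthalene-1,6-dicarboxylate
Product: 28 di-tert-butyl 4a-methyl-5-oxodecahydronaphthalene-1,6-dicarboxylate (trans-decalin; 5α-H; 10β-CH3; 4β-ester; C8 open as keto–enol mixture), via bromine-free dienone 27 (not isolated)
Conditions: H2 (1–3 atm), 10% Pd/C, Et3N, EtOAc, 20 °C, used directly on fresh 26
Reagents that add atoms: none
Why: Heterogeneous hydrogenation should cleave the alkenyl C–Br bond (Et3N takes up HBr) and saturate both C=C bonds, hydrogen reaching C5 from the α face because the β face carries the axial C10 methyl and the axial C4 ester, which gives the trans ring fusion.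

Step 17
Reactants: 28 di-tert-butyl 4a-methyl-5-oxodecahydronaphthalene-1,6-dicarboxylate
Product: 30 di-tert-butyl 1,4a-dimethyl-5-oxodecahydronaphthalene-1,6-dicarboxylate (4α-CH3; 4β-ester; 5α-H; 10β-CH3), via dilithium dianion 29 (not isolated)
Conditions: LiN(i-Pr)2 (2.3 equiv), THF, −78 → −20 °C; then MeI (1.05 equiv), −78 → 0 °C
Reagents that add atoms: iodomethane, CI
Why: Dianion alkylation, in which the first equivalent of base ties up the β-keto ester as its unreactive enolate and the second forms the more reactive C4 ester enolate, which takes methyl iodide from the equatorial α face away from the axial C10 methyl, so that the ester ends axial (β).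

Step 18
Reactants: 30 di-tert-butyl 1,4a-dimethyl-5-oxodecahydronaphthalene-1,6-dicarboxylate
Product: 32 di-tert-butyl 1,4a-dimethyl-5-{[(trifluoromethyl)sulfonyl]oxy}-1,2,3,4,4a,7,8,8a-octahydronaphthalene-1,6-dicarboxylate (C9 enol triflate; C8=C9), via sodium enolate 31 (not isolated)
Conditions: NaH, THF, 0 °C; then PhNTf2, 0 → 20 °C
Reagents that add atoms: N-phenylbis(trifluoromethanesulfonimide), O=S(=O)(N(c1ccccc1)S(=O)(=O)C(F)(F)F)C(F)(F)F
Why: O-sulfonylation of the β-keto ester enolate gives the enol triflate, the only enolisable position being C8.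

Step 19
Reactants: 32 di-tert-butyl 1,4a-dimethyl-5-{[(trifluoromethyl)sulfonyl]oxy}-1,2,3,4,4a,7,8,8a-octahydronaphthalene-1,6-dicarboxylate
Product: 33 di-tert-butyl 1,4a-dimethyl-5-(prop-2-en-1-yl)-1,2,3,4,4a,7,8,8a-octahydronaphthalene-1,6-dicarboxylate (C9 allyl; C8=C9)
Conditions: CH2=CHCH2SnBu3, Pd(PPh3)4 (5 mol%), LiCl, THF, 65 °C
Reagents that add atoms: allyltributylstannane, C=CC[Sn](CCCC)(CCCC)CCCC
Why: Stille coupling of the electron-poor alkenyl triflate with the allylstannane forms the C9–C11 bond.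

Step 20
Reactants: 33 di-tert-butyl 1,4a-dimethyl-5-(prop-2-en-1-yl)-1,2,3,4,4a,7,8,8a-octahydronaphthalene-1,6-dicarboxylate
Product: 35 di-tert-butyl 1,4a-dimethyl-5-(prop-2-en-1-yl)decahydronaphthalene-1,6-dicarboxylate (8α-ester; 9β-allyl; 9α-H), via 8-epimer 34 (not isolated)
Conditions: Li, NH3/THF, t-BuOH (1 equiv), −78 °C; NH4Cl; then KOt-Bu (0.2 equiv), t-BuOH, 40 °C
Reagents that add atoms: none
Why: Birch-type conjugate reduction of the tetrasubstituted enoate protonates C9 axially from the α face, anti to the C10 methyl, which leaves the side chain equatorial (β), and the catalytic base then moves the C8 ester to the equatorial α position trans to it.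

Step 21
Reactants: 35 di-tert-butyl 1,4a-dimethyl-5-(prop-2-en-1-yl)decahydronaphthalene-1,6-dicarboxylate
Product: 37 di-tert-butyl 5-(2-hydroxyethyl)-1,4a-dimethyldecahydronaphthalene-1,6-dicarboxylate, via aldehyde 36 (not isolated)
Conditions: O3, CH2Cl2/MeOH, −78 °C; then NaBH4, −78 → 0 °C
Reagents that add atoms: ozone, [O-][O+]=O
Why: Ozonolysis with reductive work-up removes the terminal carbon and leaves C12 as a primary alcohol, which the tert-butyl ester at C8 does not acylate.

Step 22
Reactants: 37 di-tert-butyl 5-(2-hydroxyethyl)-1,4a-dimethyldecahydronaphthalene-1,6-dicarboxylate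
Product: 38 di-tert-butyl 5-(2-iodoethyl)-1,4a-dimethyldecahydronaphthalene-1,6-dicarboxylate
Conditions: I2, PPh3, imidazole, CH2Cl2, 0 → 20 °C
Reagents that add atoms: iodine, II
Why: Appel-type iodination gives the primary iodide for the coupling.

Step 23
Reactants: 38 di-tert-butyl 5-(2-iodoethyl)-1,4a-dimethyldecahydronaphthalene-1,6-dicarboxylate; 39 3-bromofuran-2(5H)-one
Product: 40 di-tert-butyl 1,4a-dimethyl-5-[2-(2-oxo-2,5-dihydrofuran-3-yl)ethyl]decahydronaphthalene-1,6-dicarboxylate
Conditions: NiBr2(dme) (10 mol%), 4,4'-di-tert-butyl-2,2'-bipyridine (10 mol%), Zn, DMA, 25 °C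
Reagents that add atoms: none
Why: Nickel-catalysed reductive cross-electrophile coupling of a primary alkyl iodide with an alkenyl bromide forms C12–C13 and brings in the butenolide with its double bond in place.

Step 24
Reactants: 40 di-tert-butyl 1,4a-dimethyl-5-[2-(2-oxo-2,5-dihydrofuran-3-yl)ethyl]decahydronaphthalene-1,6-dicarboxylate
Product: 41 (1S,4aR,5S,6R,8aR)-1,4a-dimethyl-5-[2-(2-oxo-2,5-dihydrofuran-3-yl)ethyl]decahydronaphthalene-1,6-dicarboxylic acid (CNP0478950.1)
Conditions: CF3CO2H/CH2Cl2 (1:3), 0 → 20 °C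
Reagents that add atoms: none
Why: Acidolysis of both tert-butyl esters by loss of isobutene is independent of the hindrance at C4 and spares the butenolide.

**Compound list**
1 | 3-bromo-2-methylphenol | Cc1c(O)cccc1Br | starting material
2 | 3-bromo-6-(hydroxymethyl)-2-methylphenol (magnesium phenoxide in the flask) | Cc1c(O)c(CO)ccc1Br | intermediate
3 | 4-bromo-2-hydroxy-3-methylbenzaldehyde | Cc1c(O)c(C=O)ccc1Br | intermediate
4 | 2-(benzyloxy)-4-bromo-3-methylbenzaldehyde | Cc1c(OCc2ccccc2)c(C=O)ccc1Br | intermediate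
5 | 2-(benzyloxy)-4-bromo-3-methylbenzoic acid | Cc1c(OCc2ccccc2)c(C(=O)O)ccc1Br | intermediate
6 | tert-butyl 2-(benzyloxy)-4-bromo-3-methylbenzoate | Cc1c(OCc2ccccc2)c(C(=O)OC(C)(C)C)ccc1Br | intermediate
7 | dimethyl malonate | COC(=O)CC(=O)OC | starting material
8 | dimethyl 2-[3-(benzyloxy)-4-(tert-butoxycarbonyl)-2-methylphenyl]propanedioate | COC(=O)C(C(=O)OC)c1ccc(C(=O)OC(C)(C)C)c(OCc2ccccc2)c1C | intermediate
9 | 2-[3-(benzyloxy)-4-(tert-butoxycarbonyl)-2-methylphenyl]propanedioic acid | OC(=O)C(C(=O)O)c1ccc(C(=O)OC(C)(C)C)c(OCc2ccccc2)c1C | intermediate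
10 | 2-[3-(benzyloxy)-4-(tert-butoxycarbonyl)-2-methylphenyl]acetic acid | OC(=O)Cc1ccc(C(=O)OC(C)(C)C)c(OCc2ccccc2)c1C | intermediate
11 | (4S)-4-benzyl-1,3-oxazolidin-2-one | O=C1N[C@@H](Cc2ccccc2)CO1 | starting material
12 | mixed anhydride of 10 with pivalic acid | CC(C)(C)C(=O)OC(=O)Cc1ccc(C(=O)OC(C)(C)C)c(OCc2ccccc2)c1C | intermediate
13 | tert-butyl 2-(benzyloxy)-4-{2-[(4S)-4-benzyl-2-oxo-1,3-oxazolidin-3-yl]-2-oxoethyl}-3-methylbenzoate | Cc1c(CC(=O)N2[C@@H](Cc3ccccc3)COC2=O)ccc(C(=O)OC(C)(C)C)c1OCc1ccccc1 | intermediate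
14 | allyl bromide | C=CCBr | starting material
15 | sodium (Z)-enolate of 13 | Cc1c(/C=C(\[O-])N2[C@@H](Cc3ccccc3)COC2=O)ccc(C(=O)OC(C)(C)C)c1OCc1ccccc1.[Na+] | intermediate
16 | tert-butyl 2-(benzyloxy)-4-{(2S)-1-[(4S)-4-benzyl-2-oxo-1,3-oxazolidin-3-yl]-1-oxopent-4-en-2-yl}-3-methylbenzoate | Cc1c([C@H](CC=C)C(=O)N2[C@@H](Cc3ccccc3)COC2=O)ccc(C(=O)OC(C)(C)C)c1OCc1ccccc1 | intermediate
17 | (2S)-2-[3-(benzyloxy)-4-(tert-butoxycarbonyl)-2-methylphenyl]pent-4-eneperoxoic acid | Cc1c([C@H](CC=C)C(=O)OO)ccc(C(=O)OC(C)(C)C)c1OCc1ccccc1 | intermediate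
18 | (2S)-2-[3-(benzyloxy)-4-(tert-butoxycarbonyl)-2-methylphenyl]pent-4-enoic acid | Cc1c([C@H](CC=C)C(=O)O)ccc(C(=O)OC(C)(C)C)c1OCc1ccccc1 | intermediate
19 | tert-butyl 2-(benzyloxy)-4-[(2S)-1-tert-butoxy-1-oxopent-4-en-2-yl]-3-methylbenzoate | Cc1c([C@H](CC=C)C(=O)OC(C)(C)C)ccc(C(=O)OC(C)(C)C)c1OCc1ccccc1 | intermediate
20 | B-alkyl-9-borabicyclo[3.3.1]nonane adduct of 19 (boron on the terminal carbon) | Cc1c([C@H](CCCB2C3CCCC2CCC3)C(=O)OC(C)(C)C)ccc(C(=O)OC(C)(C)C)c1OCc1ccccc1 | intermediate
21 | tert-butyl 2-(benzyloxy)-4-[(2S)-1-tert-butoxy-5-hydroxy-1-oxopentan-2-yl]-3-methylbenzoate | Cc1c([C@H](CCCO)C(=O)OC(C)(C)C)ccc(C(=O)OC(C)(C)C)c1OCc1ccccc1 | intermediate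
22 | tert-butyl 4-[(2S)-1-tert-butoxy-5-hydroxy-1-oxopentan-2-yl]-2-hydroxy-3-methylbenzoate | Cc1c([C@H](CCCO)C(=O)OC(C)(C)C)ccc(C(=O)OC(C)(C)C)c1O | intermediate
23 | tert-butyl 5-bromo-4-[(2S)-1-tert-butoxy-5-hydroxy-1-oxopentan-2-yl]-2-hydroxy-3-methylbenzoate | Cc1c([C@H](CCCO)C(=O)OC(C)(C)C)c(Br)cc(C(=O)OC(C)(C)C)c1O | intermediate
24 | tert-butyl 5-bromo-4-[(2S)-1-tert-butoxy-5-iodo-1-oxopentan-2-yl]-2-hydroxy-3-methylbenzoate (key-step precursor) | Cc1c([C@H](CCCI)C(=O)OC(C)(C)C)c(Br)cc(C(=O)OC(C)(C)C)c1O | intermediate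
25 | potassium phenoxide of 24 | Cc1c([C@H](CCCI)C(=O)OC(C)(C)C)c(Br)cc(C(=O)OC(C)(C)C)c1[O-].[K+] | intermediate
26 | di-tert-butyl 8-bromo-4a-methyl-5-oxo-1,2,3,4,4a,5-hexahydronaphthalene-1,6-dicarboxylate (4β-ester, 10β-CH3; key-step product) | C[C@]12CCC[C@H](C(=O)OC(C)(C)C)C1=C(Br)C=C(C(=O)OC(C)(C)C)C2=O | intermediate
27 | di-tert-butyl 4a-methyl-5-oxo-1,2,3,4,4a,5-hexahydronaphthalene-1,6-dicarboxylate (bromine-free dienone) | C[C@]12CCC[C@H](C(=O)OC(C)(C)C)C1=CC=C(C(=O)OC(C)(C)C)C2=O | intermediate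
28 | di-tert-butyl 4a-methyl-5-oxodecahydronaphthalene-1,6-dicarboxylate (trans-fused, 5α-H, 4β-ester) | C[C@]12CCC[C@H](C(=O)OC(C)(C)C)[C@@H]1CCC(C(=O)OC(C)(C)C)C2=O | intermediate
29 | dilithium dianion of 28 (β-keto ester enolate and C4 ester enolate) | C[C@]12CCCC(=C([O-])OC(C)(C)C)[C@@H]1CCC(C(=O)OC(C)(C)C)=C2[O-].[Li+].[Li+] | intermediate
30 | di-tert-butyl 1,4a-dimethyl-5-oxodecahydronaphthalene-1,6-dicarboxylate (4α-CH3, 4β-ester) | C[C@]12CCC[C@](C)(C(=O)OC(C)(C)C)[C@@H]1CCC(C(=O)OC(C)(C)C)C2=O | intermediate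
31 | sodium enolate of 30 | C[C@]12CCC[C@](C)(C(=O)OC(C)(C)C)[C@@H]1CCC(C(=O)OC(C)(C)C)=C2[O-].[Na+] | intermediate
32 | C9 enol triflate of 30 | C[C@]12CCC[C@](C)(C(=O)OC(C)(C)C)[C@@H]1CCC(C(=O)OC(C)(C)C)=C2OS(=O)(=O)C(F)(F)F | intermediate
33 | C9-allyl C8=C9 enoate | C[C@]12CCC[C@](C)(C(=O)OC(C)(C)C)[C@@H]1CCC(C(=O)OC(C)(C)C)=C2CC=C | intermediate
34 | 8-epimer of 35 (8β-ester) | C[C@]12CCC[C@](C)(C(=O)OC(C)(C)C)[C@@H]1CC[C@H](C(=O)OC(C)(C)C)[C@@H]2CC=C | intermediate
35 | di-tert-butyl 1,4a-dimethyl-5-(prop-2-en-1-yl)decahydronaphthalene-1,6-dicarboxylate (8α-ester, 9β-allyl) | C[C@]12CCC[C@](C)(C(=O)OC(C)(C)C)[C@@H]1CC[C@@H](C(=O)OC(C)(C)C)[C@@H]2CC=C | intermediate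
36 | C12 aldehyde | C[C@]12CCC[C@](C)(C(=O)OC(C)(C)C)[C@@H]1CC[C@@H](C(=O)OC(C)(C)C)[C@@H]2CC=O | intermediate
37 | di-tert-butyl 5-(2-hydroxyethyl)-1,4a-dimethyldecahydronaphthalene-1,6-dicarboxylate | C[C@]12CCC[C@](C)(C(=O)OC(C)(C)C)[C@@H]1CC[C@@H](C(=O)OC(C)(C)C)[C@@H]2CCO | intermediate
38 | di-tert-butyl 5-(2-iodoethyl)-1,4a-dimethyldecahydronaphthalene-1,6-dicarboxylate | C[C@]12CCC[C@](C)(C(=O)OC(C)(C)C)[C@@H]1CC[C@@H](C(=O)OC(C)(C)C)[C@@H]2CCI | intermediate
39 | 3-bromofuran-2(5H)-one | O=C1OCC=C1Br | starting material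
40 | di-tert-butyl ester of the target | C[C@]12CCC[C@](C)(C(=O)OC(C)(C)C)[C@@H]1CC[C@@H](C(=O)OC(C)(C)C)[C@@H]2CCC1=CCOC1=O | intermediate
41 | (1S,4aR,5S,6R,8aR)-1,4a-dimethyl-5-[2-(2-oxo-2,5-dihydrofuran-3-yl)ethyl]decahydronaphthalene-1,6-dicarboxylic acid | C[C@]12CCC[C@](C)(C(=O)O)[C@@H]1CC[C@@H](C(=O)O)[C@@H]2CCC1=CCOC1=O | target

**Step count**
Total: 24 steps. Longest linear sequence: 24 steps (1 → 41).

**Steps most likely to fail**

Step 15. What may go wrong: alkylation at the bromine-bearing para carbon C6 or intermolecular O-alkylation outruns attack at C10, or the ester-stabilised phenoxide reacts too slowly at carbon and the iodide is lost by elimination. Fallback (known chemistry): the dearomatising alkylation is moved to the ester-free phenol, whose simple alkylphenoxide belongs to the class on which the intramolecular ortho C-alkylation is established, and the C8 carboxyl is added afterwards. It sets out from 1. Benzylation (BnBr, K2CO3) gives 1-(benzyloxy)-3-bromo-2-methylbenzene F1. The operations of steps 5 to 11 then give in turn the arylmalonate F2, the arylacetic acid F3, the N-acyl oxazolidinone F4, its (S)-allylation product F5, the pentenoic acid F6, the tert-butyl ester F7 and the primary alcohol F8. Hydrogenolysis gives the phenol F9, para-selective bromination (Bu4NBr3) the 6-bromophenol F10, and iodination as in step 14 the iodide F11. KOt-Bu in t-BuOH closes ring A to the bromodienone F12 under the same allylic-strain control, and immediate hydrogenation (H2, Pd/C, Et3N) gives the trans-decalone F13. Its kinetic lithium enolate (LiN(i-Pr)2, −78 °C; C8 is the only enolisable ketone position) is carboxylated with CO2 to the β-keto acid F14, and esterification of the cold crude acid with tert-butyl 2,2,2-trichloroacetimidate comes back to the route at 28.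

Step 16. What may go wrong: hydrogen is delivered in part to the β face of C5, giving the cis ring fusion, or the C5=C6 bond is saturated before the C–Br bond is cleaved, which leaves a secondary bromide. Fallback: the two events are separated and C5 is set by protonation instead of surface hydrogenation. From 26, hydrodebromination with Bu3SnH and catalytic Pd(PPh3)4 gives the bromine-free dienone 27. Dissolving-metal reduction (Li, NH3/THF, t-BuOH, −78 °C) should add the hydrogen at C5 axially, anti to the C10 methyl, and give after quench the trans-fused Δ6 β-keto ester F15. Hydrogenation of the remaining disubstituted double bond (H2, Pd/C), which creates no stereocentre, comes back to the route at 28.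

Step 23. What may go wrong: the alkyl radical adds in conjugate fashion to the β-carbon of the bromobutenolide, or the bromobutenolide is reduced or dimerised faster than it cross-couples. Fallback: the C12–C13 bond is made by enolate alkylation and the butenolide double bond is introduced afterwards. From 38, alkylation of the lithium enolate of 3-(phenylsulfanyl)oxolan-2-one (LiN(SiMe3)2, THF/HMPA) gives the α-alkyl-α-(phenylsulfanyl)lactone F16 (either epimer at the lactone α-carbon). Oxidation with mCPBA at −78 °C gives the sulfoxide F17. Thermolysis in toluene at 110 °C eliminates the sulfoxide toward the ring CH2 and gives the endocyclic butenolide, which comes back to the route at 40.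

**Further compounds**
F1 | step 15 | 1-(benzyloxy)-3-bromo-2-methylbenzene | Cc1c(OCc2ccccc2)cccc1Br
F2 | step 15 | dimethyl 2-[3-(benzyloxy)-2-methylphenyl]propanedioate | COC(=O)C(C(=O)OC)c1cccc(OCc2ccccc2)c1C
F3 | step 15 | 2-[3-(benzyloxy)-2-methylphenyl]acetic acid | OC(=O)Cc1cccc(OCc2ccccc2)c1C
F4 | step 15 | (4S)-4-benzyl-3-{[3-(benzyloxy)-2-methylphenyl]acetyl}-1,3-oxazolidin-2-one | O=C(Cc1cccc(OCc2ccccc2)c1C)N1[C@@H](Cc2ccccc2)COC1=O
F5 | step 15 | (4S)-4-benzyl-3-{(2S)-2-[3-(benzyloxy)-2-methylphenyl]pent-4-enoyl}-1,3-oxazolidin-2-one | Cc1c([C@H](CC=C)C(=O)N2[C@@H](Cc3ccccc3)COC2=O)cccc1OCc1ccccc1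
F6 | step 15 | (2S)-2-[3-(benzyloxy)-2-methylphenyl]pent-4-enoic acid | Cc1c([C@H](CC=C)C(=O)O)cccc1OCc1ccccc1
F7 | step 15 | tert-butyl (2S)-2-[3-(benzyloxy)-2-methylphenyl]pent-4-enoate | Cc1c([C@H](CC=C)C(=O)OC(C)(C)C)cccc1OCc1ccccc1
F8 | step 15 | tert-butyl (2S)-2-[3-(benzyloxy)-2-methylphenyl]-5-hydroxypentanoate | Cc1c([C@H](CCCO)C(=O)OC(C)(C)C)cccc1OCc1ccccc1
F9 | step 15 | tert-butyl (2S)-5-hydroxy-2-(3-hydroxy-2-methylphenyl)pentanoate | Cc1c([C@H](CCCO)C(=O)OC(C)(C)C)cccc1O
F10 | step 15 | tert-butyl (2S)-2-(6-bromo-3-hydroxy-2-methylphenyl)-5-hydroxypentanoate | Cc1c([C@H](CCCO)C(=O)OC(C)(C)C)c(Br)ccc1O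
F11 | step 15 | tert-butyl (2S)-2-(6-bromo-3-hydroxy-2-methylphenyl)-5-iodopentanoate | Cc1c([C@H](CCCI)C(=O)OC(C)(C)C)c(Br)ccc1O
F12 | step 15 | tert-butyl 8-bromo-4a-methyl-5-oxo-1,2,3,4,4a,5-hexahydronaphthalene-1-carboxylate (4β-ester, 10β-CH3) | C[C@]12CCC[C@H](C(=O)OC(C)(C)C)C1=C(Br)C=CC2=O
F13 | step 15 | tert-butyl 4a-methyl-5-oxodecahydronaphthalene-1-carboxylate (trans-fused, 5α-H) | C[C@]12CCC[C@H](C(=O)OC(C)(C)C)[C@@H]1CCCC2=O
F14 | step 15 | 5-(tert-butoxycarbonyl)-8a-methyl-1-oxodecahydronaphthalene-2-carboxylic acid | C[C@]12CCC[C@H](C(=O)OC(C)(C)C)[C@@H]1CCC(C(=O)O)C2=O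
F15 | step 16 | di-tert-butyl 4a-methyl-5-oxo-1,2,3,4,4a,5,6,8a-octahydronaphthalene-1,6-dicarboxylate (5α-H, C6=C7) | C[C@]12CCC[C@H](C(=O)OC(C)(C)C)[C@@H]1C=CC(C(=O)OC(C)(C)C)C2=O
F16 | step 23 | di-tert-butyl 1,4a-dimethyl-5-{2-[2-oxo-3-(phenylsulfanyl)oxolan-3-yl]ethyl}decahydronaphthalene-1,6-dicarboxylate | C[C@]12CCC[C@](C)(C(=O)OC(C)(C)C)[C@@H]1CC[C@@H](C(=O)OC(C)(C)C)[C@@H]2CCC1(Sc2ccccc2)CCOC1=O
F17 | step 23 | di-tert-butyl 5-{2-[3-(benzenesulfinyl)-2-oxooxolan-3-yl]ethyl}-1,4a-dimethyldecahydronaphthalene-1,6-dicarboxylate | C[C@]12CCC[C@](C)(C(=O)OC(C)(C)C)[C@@H]1CC[C@@H](C(=O)OC(C)(C)C)[C@@H]2CCC1(S(=O)c2ccccc2)CCOC1=O
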